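Atom labels used throughout: ring B is C1 (acetyl), C2 (OH), C3 (O-acyl), C4 (OH), C5 (H), C6 (pentyl). Ring A is C1′ (carboxyl), C2′ (OMe), C4′ (OH), C6′ (propyl).

## The problem

Compound 16 is a meta-depside. Ring A is held by one ester to O3 of ring B, a pentasubstituted benzene with acetyl at C1, OH at C2, the acyloxy group at C3, OH at C4, H at C5 and pentyl at C6. There is no stereocentre and no stable axis, so every difficulty is one of position. Ring B carries three oxygens in a row, of which only the middle one is acylated. No cheap arene combines this 1,2,3-trioxygenation with the acetyl and pentyl groups: olivetol 1 supplies O2, O4 and the chain, but not O3. The ester is ortho-substituted four times (C2′–OMe and C6′–propyl beside the acyl carbon, C2–OH and C4–OH beside O3), so acyl transfer to O3 is slow, and the finished ester can move to O2 or O4 or be cleaved by base or nucleophiles. Ring A has its methyl on the chelated O2′ and leaves the more reactive O4′ free, the reverse of what direct methylation gives. The free phenols, the aryl ester and the aryl ketone together demand a neutral end-game.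

The feature that opens the problem is C3 itself, for three reasons:
- It lies between C2–OH and C4–OH of a resorcinol. That makes it the α-carbon of a masked 1,3-dicarbonyl unit and the most nucleophilic ring atom.
- The C2–OH···O=C(acetyl) chelate fixes double-bond character in C3=C4.
- The C2′ and C6′ groups that hinder acyl transfer also shield the acyl carbon of any O-electrophilic derivative of the acid.

Hence the C3–O bond, not the acyl–O bond, can be the one that is made, with O3 arriving already acylated.

## Retrosynthesis

**16 ⇒ 15.** Only the O4′–H bond is changed, to O4′–CH2Ph. One protecting group is unavoidable, because the oxidising derivative of the acid used below cannot carry a free phenol of its own. Benzyl is chosen because it leaves under neutral, non-nucleophilic conditions that move no acyl group. The forward reaction only has to spare a hindered ester and a chelated ketone.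

**15 ⇒ 3 + 11.** The aryl–oxygen bond C3–O3 is cut, not the neighbouring acyl–oxygen bond.
- Cutting acyl–O leaves a pyrogallol whose three hydroxyls must be told apart and whose O3 must first be installed.
- Cutting C3–O leaves ketone 3, which has a C–H at C3, no protecting group and one oxygen fewer, and diaroyl peroxide 11, an "RCO2+" form of the acid.
- One operation then creates the third oxygen of ring B, the ester and its position.
- The forward reaction must attack O–O rather than C=O (secured by the C2′/C6′ shield) and react through C3 rather than C5 (secured by the chelate and by the C6 pentyl group).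

**11 ⇒ 9 (through acid chloride 10).** The O–O bond is cut. A symmetrical peroxide is preferred to a mixed one, because both oxygens then deliver the same acyl group and no unshielded carbonyl is offered to the phenoxide. The half that leaves in the key step is acid 9 itself and returns to this stage.

**9 ⇒ 8 ⇒ 6 (through monobenzyl ether 7).** The oxidation level at C1′ is lowered, and the O2′–CH3 and O4′–CH2Ph bonds are cut. The aldehyde level avoids saponification of a di-ortho-substituted ester. The reversed O-pattern of ring A costs nothing once the protecting group is placed first: O4′ reacts first and takes the benzyl, and the chelated O2′ takes the methyl afterwards.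

**6 ⇒ 4 (through iminium salt 5).** The C1′–CHO bond is cut. Divarinol 4 is symmetrical, so its two positions para to a hydroxyl are equivalent and only attack between the hydroxyls has to be avoided.

**3 ⇒ 1 (through ketiminium salt 2).** The C1–acetyl bond is cut. Olivetol 1 is commercial and symmetrical in the same sense. The acetyl group is introduced before the key step because it differentiates O2 from O4 and biases C3 over C5.

## Roads not taken

**Alternative 1:** cut the acyl–O3 bond (the obvious route).
- Forward key step: acid 9 is esterified with 1-[2,4-bis(benzyloxy)-3-hydroxy-6-pentylphenyl]ethan-1-one A1 through a mixed anhydride or a carbodiimide. This gives the tribenzyl depside A2, which is hydrogenolysed to 16.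
- A1 needs a separate oxygenation of C3 and the benzylation of both O4 and the reluctant chelated O2, several steps from 3.
- The coupling joins a di-ortho-substituted acid to a di-ortho-substituted phenol, the least favourable case of acyl transfer.
- The chosen plan spends no step on O3 and none on protecting ring B, and it uses the steric shielding as a control element.

**Alternative 2:** copy the presumed biosynthesis stepwise.
- Forward key steps: 3 is acylated at the free O4 to give the para-depside A3. C3 is then hydroxylated to give the 3-hydroxy para-depside A4. The acyl group then shifts from O4 to O3 to give 15.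
- The last step is sound, because the O3 ester is the more stable isomer.
- The middle step has no chemical equivalent. Acylation of O4 removes the stronger donor, and the remaining chelated O2–H directs electrophilic or persulfate (Elbs) oxygenation para, to C5.
- The chosen plan keeps the idea of late oxygenation at C3 but merges hydroxylation and acyl placement into one event, carried out on the more nucleophilic unacylated ring.

**Alternative 3:** build ring A last, cutting C1′–C2′ and C5′–C6′.
- Forward key step: A1 is esterified with the unhindered hex-2-ynoic acid to give ynoate A5. A Diels–Alder reaction with 1,1-dimethoxy-3-(trimethylsilyloxy)buta-1,3-diene A6 and loss of methanol gives A7, with C2′–OMe and C4′–OH in place. Hydrogenolysis then gives 16.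
- This solves the hindered esterification and the O-pattern of ring A.
- It still needs A1, that is, the whole ring B problem. Diene A6 must be prepared in several steps, and β-alkyl ynoates need long heating.
- It solves only the ring A part of the problem, and it is longer than the chosen route.

Key step: step 6

Assumption: the SMILES contains no stereocentre, no stereogenic double bond and no configurationally stable axis. Compound 16 is therefore achiral, and the request for a single enantiomer needs no stereocontrolled step.

## Route

Step 1
Reactants: 1 olivetol (5-pentylbenzene-1,3-diol)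
Product: 3 1-(2,4-dihydroxy-6-pentylphenyl)ethan-1-one, via ketiminium chloride 2 (not isolated)
Conditions: MeCN (1.5 equiv), ZnCl2, HCl (g), Et2O, 0 °C; decant; H2O, reflux
Reagents that add atoms: acetonitrile, CC#N; water, O
Why: Hoesch reaction; the activated nitrile attacks para to one hydroxyl and ortho to the other, the usual site in 5-alkylresorcinols, and the two such positions of 1 are equivalent. The iminium group of 2 deactivates the ring against a second acylation and is hydrolysed to the chelated ketone.

Step 2
Reactants: 4 divarinol (5-propylbenzene-1,3-diol)
Product: 6 2,4-dihydroxy-6-propylbenzaldehyde, via aryl iminium chloride 5 (not isolated)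
Conditions: POCl3 (1.2 equiv), DMF, 0 °C to rt; then ice-water, 50 °C
Reagents that add atoms: N,N-dimethylformamide, CN(C)C=O; water, O
Why: Vilsmeier–Haack formylation; the chloroiminium ion attacks para to a hydroxyl as in other 5-alkylresorcinols. Iminium salt 5 prevents a second formylation until it is hydrolysed.

Step 3
Reactants: 6 2,4-dihydroxy-6-propylbenzaldehyde
Product: 8 4-(benzyloxy)-2-methoxy-6-propylbenzaldehyde, via monobenzyl ether 7 (not isolated)
Conditions: BnBr (1.0 equiv), K2CO3 (1.1 equiv), DMF, rt; then MeI (2 equiv), K2CO3 (2 equiv), 45 °C
Reagents that add atoms: benzyl bromide, BrCc1ccccc1; iodomethane, CI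
Why: Two Williamson etherifications in the order the substrate dictates: O4′–H (para to CHO, unchelated) is the more acidic and reacts first, while O2′–H is chelated to the aldehyde and reacts only on warming with excess of the small electrophile. The protecting group thus lands on the oxygen that must end free, and the methyl on the chelated one.

Step 4
Reactants: 8 4-(benzyloxy)-2-methoxy-6-propylbenzaldehyde
Product: 9 4-(benzyloxy)-2-methoxy-6-propylbenzoic acid
Conditions: NaClO2, NaH2PO4, 2-methylbut-2-ene, t-BuOH/H2O, rt
Reagents that add atoms: sodium chlorite, [Na+].[O-]Cl=O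
Why: Pinnick oxidation, which tolerates di-ortho-substituted electron-rich benzaldehydes and benzyl ethers. The alkene removes hypochlorous acid before it can chlorinate C3′ or C5′.

Step 5
Reactants: 9 4-(benzyloxy)-2-methoxy-6-propylbenzoic acid (2 equiv per product)
Product: 11 bis[4-(benzyloxy)-2-methoxy-6-propylbenzoyl] peroxide, via acid chloride 10 (not isolated)
Conditions: (COCl)2, cat. DMF, CH2Cl2, 0 °C to rt, evaporate; Na2O2 (0.55 equiv), toluene/H2O, 0–5 °C, dark
Reagents that add atoms: sodium peroxide, [Na+].[Na+].[O-][O-]
Why: Standard preparation of diaroyl peroxides from aroyl chlorides and sodium peroxide, also known for di-ortho-substituted aroyl chlorides. The peroxide anion is a small α-effect nucleophile, and the donor-substituted chloride reacts with acylium character, which offsets the hindrance. Compound 11 is kept cold and dark, handled on a small scale and used without storage.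

Step 6
Reactants: 3 1-(2,4-dihydroxy-6-pentylphenyl)ethan-1-one; 11 bis[4-(benzyloxy)-2-methoxy-6-propylbenzoyl] peroxide
Product: 15 3-acetyl-2,6-dihydroxy-4-pentylphenyl 4-(benzyloxy)-2-methoxy-6-propylbenzoate, via sodium phenoxide 12 (not isolated), via aryl peroxyester 13 (not isolated), via cyclohexadienone 14 (not isolated)
Conditions: NaH (1.0 equiv), THF, 0 °C; then 11 (1.0 equiv), THF/toluene, −20 °C to rt, dark, Ar; 1 M HCl
Reagents that add atoms: none
Why: This is the polar ortho-aroyloxylation of a phenol by a diaroyl peroxide, the aromatic counterpart of the α-benzoyloxylation of 1,3-dicarbonyl enolates with dibenzoyl peroxide. One equivalent of base removes O4–H (O2–H is locked in the chelate to the acetyl oxygen); phenoxide 12 displaces carboxylate from one peroxide oxygen of 11; the weak O–O bond of peroxyester 13 then breaks in a six-membered [3,3] shift (C3=C4–O–O–C=O) to dienone 14, which enolises to 15, and direct attack of C3 on the O–O bond would lead to the same 14. Attack at O–O rather than at C=O is secured by C2′–OMe and C6′–propyl, which twist and shield both acyl carbons as in mesitoates, whereas the peroxide oxygens lie outside this shield. C3 is preferred to C5 because the O2–H···O=C chelate fixes C1=C2 and hence C3=C4 double-bond character, the same bias that sends the Claisen rearrangement of 4-allyloxy-2-hydroxyacetophenones and the C-alkylation of resacetophenone anions to C3; in addition C5 is crowded by the C6 pentyl group, and C1 is quaternary and cannot rearomatise. Which oxygen carries the acyl group is not a selectivity question, because O3 arrives acylated, and 15 is also the most stable acyl isomer (O2–H stays chelated, O4–H stays conjugated para to the acetyl group), so any migration corrects itself. Over-reaction is limited because the acyloxy group lowers the nucleophilicity of the product and 15 has no free catechol unit that could go on to an o-quinone. No ring is closed, and the sp3 carbon C3 of 14 is lost on enolisation, so no stereochemical control is needed. The second half of 11 leaves as the sodium salt of 9 and is recovered for step 5.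

Step 7
Reactants: 15 3-acetyl-2,6-dihydroxy-4-pentylphenyl 4-(benzyloxy)-2-methoxy-6-propylbenzoate
Product: 16 3-acetyl-2,6-dihydroxy-4-pentylphenyl 4-hydroxy-2-methoxy-6-propylbenzoate (target)
Conditions: H2 (1 atm), 10% Pd/C, EtOAc, rt
Reagents that add atoms: none
Why: Hydrogenolysis of an aryl benzyl ether under neutral conditions, the customary last step for depsides. The hindered aryl ester and the chelated, di-ortho-substituted ketone should not be reduced at 1 atm in a neutral aprotic solvent, and no base or nucleophile is present to move the acyl group.

## Compound list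

1 | olivetol (5-pentylbenzene-1,3-diol) | CCCCCc1cc(O)cc(O)c1 | starting material
2 | 1-(2,4-dihydroxy-6-pentylphenyl)ethan-1-iminium chloride | CCCCCc1cc(O)cc(O)c1C(C)=[NH2+].[Cl-] | intermediate
3 | 1-(2,4-dihydroxy-6-pentylphenyl)ethan-1-one | CCCCCc1cc(O)cc(O)c1C(C)=O | intermediate
4 | divarinol (5-propylbenzene-1,3-diol) | CCCc1cc(O)cc(O)c1 | starting material
5 | [(2,4-dihydroxy-6-propylphenyl)methylidene]dimethylazanium chloride | CCCc1cc(O)cc(O)c1C=[N+](C)C.[Cl-] | intermediate
6 | 2,4-dihydroxy-6-propylbenzaldehyde | CCCc1cc(O)cc(O)c1C=O | intermediate
7 | 4-(benzyloxy)-2-hydroxy-6-propylbenzaldehyde | CCCc1cc(OCc2ccccc2)cc(O)c1C=O | intermediate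
8 | 4-(benzyloxy)-2-methoxy-6-propylbenzaldehyde | CCCc1cc(OCc2ccccc2)cc(OC)c1C=O | intermediate
9 | 4-(benzyloxy)-2-methoxy-6-propylbenzoic acid | CCCc1cc(OCc2ccccc2)cc(OC)c1C(=O)O | intermediate
10 | 4-(benzyloxy)-2-methoxy-6-propylbenzoyl chloride | CCCc1cc(OCc2ccccc2)cc(OC)c1C(=O)Cl | intermediate
11 | bis[4-(benzyloxy)-2-methoxy-6-propylbenzoyl] peroxide | CCCc1cc(OCc2ccccc2)cc(OC)c1C(=O)OOC(=O)c1c(CCC)cc(OCc2ccccc2)cc1OC | intermediate
12 | sodium 4-acetyl-3-hydroxy-5-pentylphenolate | CCCCCc1cc([O-])cc(O)c1C(C)=O.[Na+] | intermediate
13 | 4-acetyl-3-hydroxy-5-pentylphenyl 4-(benzyloxy)-2-methoxy-6-propylbenzenecarboperoxoate | CCCCCc1cc(OOC(=O)c2c(CCC)cc(OCc3ccccc3)cc2OC)cc(O)c1C(C)=O | intermediate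
14 | 3-acetyl-2-hydroxy-6-oxo-4-pentylcyclohexa-2,4-dien-1-yl 4-(benzyloxy)-2-methoxy-6-propylbenzoate (racemic, transient sp3 carbon) | CCCCCC1=CC(=O)C(OC(=O)c2c(CCC)cc(OCc3ccccc3)cc2OC)C(O)=C1C(C)=O | intermediate
15 | 3-acetyl-2,6-dihydroxy-4-pentylphenyl 4-(benzyloxy)-2-methoxy-6-propylbenzoate | CCCCCc1cc(O)c(OC(=O)c2c(CCC)cc(OCc3ccccc3)cc2OC)c(O)c1C(C)=O | intermediate
16 | 3-acetyl-2,6-dihydroxy-4-pentylphenyl 4-hydroxy-2-methoxy-6-propylbenzoate (achiral) | CCCCCc1cc(O)c(OC(=O)c2c(CCC)cc(O)cc2OC)c(O)c1C(C)=O | target

## Step count and risks

Total step count: 7.
Longest linear sequence: 6 steps (4 → 6 → 8 → 9 → 11 → 15 → 16). Step 1 is the one-step side branch.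

**Step 6 (key step).** Three failures are most likely:
- Loss of site selectivity, either by reaction through C5 or by a second aroyloxylation of the product phenoxide.
- Acyl transfer by attack on a carbonyl carbon of 11 in spite of the shielding.
- Single-electron transfer from the phenoxide to the peroxide, followed by cage escape, decarboxylation of the aroyloxy radical and phenol coupling.

The fallback sets out from 3 and 9 and comes back at 15. It installs O3 first and acylates afterwards. Duff formylation of 3 at C3 (hexamethylenetetramine, TFA, heat, then aqueous acid) gives 3-acetyl-2,6-dihydroxy-4-pentylbenzaldehyde F1. Dakin oxidation (H2O2, aqueous NaOH, 0 °C, argon) is faster for the aldehyde than for the hindered chelated ketone and gives 1-(2,3,4-trihydroxy-6-pentylphenyl)ethan-1-one F2. F2 is esterified with 9 through the mixed trifluoroacetic anhydride (TFAA, toluene, rt). O3 is the only hydroxyl not conjugated with the acetyl group, so it should be the most nucleophilic. A final equilibration with a trace of tertiary amine lets any O4 ester move to the more stable O3 position, giving 15.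

**Step 5.** The second acylation, of the peracid anion by the hindered chloride 10, may be slower than hydrolysis, so the reaction may stall at the peracid stage. The electron-rich peroxide may also decompose by ionic carboxy-inversion during isolation.

The fallback sets out from 9 and comes back at 15. It replaces the O–O bond by iodine(III) as the carrier of electrophilic carboxylate. Ligand exchange of PhI(OAc)2 with two equivalents of 9 (chlorobenzene, reduced pressure to remove acetic acid) gives bis[4-(benzyloxy)-2-methoxy-6-propylbenzoyloxy](phenyl)-λ3-iodane F3. With 3 in CH2Cl2, F3 should bind O4 and hand one carboxylate ligand to C3 (Wessely-type ortho-acyloxylation followed by enolisation). Formation of a C3 iodonium ylide is the competing process to watch.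

**Step 1.** Competing attack at the carbon between the two hydroxyls, or O-imidate formation, would lower the regiochemical purity.

The fallback sets out from 1 and comes back at 3. It closes the position between the oxygens by O-alkylation. Methylation (MeI, K2CO3, acetone) gives 1,3-dimethoxy-5-pentylbenzene F4. Friedel–Crafts acetylation (AcCl, SnCl4, CH2Cl2, 0 °C) para to a methoxy group gives 1-(2,4-dimethoxy-6-pentylphenyl)ethan-1-one F5. BBr3 (CH2Cl2, −78 °C to rt) removes both methyl groups to give 3.

**Step 4.** Electrophilic chlorination of the very electron-rich ring may occur if hypochlorous acid escapes the scavenger.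

The fallback sets out from 4 and comes back at 9. It brings in C1′ at the acid level. Carboxylation with methyl magnesium carbonate (DMF, 120 °C) gives 2,4-dihydroxy-6-propylbenzoic acid F6. BnBr (2 equiv) and K2CO3 give benzyl 4-(benzyloxy)-2-hydroxy-6-propylbenzoate F7. MeI and K2CO3 in DMF give benzyl 4-(benzyloxy)-2-methoxy-6-propylbenzoate F8. Saponification (KOH, DMSO/H2O, 90 °C) gives 9.

## Further compounds

F1 | step 6 | 3-acetyl-2,6-dihydroxy-4-pentylbenzaldehyde | CCCCCc1cc(O)c(C=O)c(O)c1C(C)=O
F2 | step 6 | 1-(2,3,4-trihydroxy-6-pentylphenyl)ethan-1-one | CCCCCc1cc(O)c(O)c(O)c1C(C)=O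
F3 | step 5 | bis[4-(benzyloxy)-2-methoxy-6-propylbenzoyloxy](phenyl)-λ3-iodane | CCCc1cc(OCc2ccccc2)cc(OC)c1C(=O)OI(OC(=O)c1c(CCC)cc(OCc2ccccc2)cc1OC)c1ccccc1
F4 | step 1 | 1,3-dimethoxy-5-pentylbenzene | CCCCCc1cc(OC)cc(OC)c1
F5 | step 1 | 1-(2,4-dimethoxy-6-pentylphenyl)ethan-1-one | CCCCCc1cc(OC)cc(OC)c1C(C)=O
F6 | step 4 | 2,4-dihydroxy-6-propylbenzoic acid | CCCc1cc(O)cc(O)c1C(=O)O
F7 | step 4 | benzyl 4-(benzyloxy)-2-hydroxy-6-propylbenzoate | CCCc1cc(OCc2ccccc2)cc(O)c1C(=O)OCc1ccccc1
F8 | step 4 | benzyl 4-(benzyloxy)-2-methoxy-6-propylbenzoate | CCCc1cc(OCc2ccccc2)cc(OC)c1C(=O)OCc1ccccc1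
A1 | alternative 1 | 1-[2,4-bis(benzyloxy)-3-hydroxy-6-pentylphenyl]ethan-1-one | CCCCCc1cc(OCc2ccccc2)c(O)c(OCc2ccccc2)c1C(C)=O
A2 | alternative 1 | 3-acetyl-2,6-bis(benzyloxy)-4-pentylphenyl 4-(benzyloxy)-2-methoxy-6-propylbenzoate | CCCCCc1cc(OCc2ccccc2)c(OC(=O)c2c(CCC)cc(OCc3ccccc3)cc2OC)c(OCc2ccccc2)c1C(C)=O
A3 | alternative 2 | 4-acetyl-3-hydroxy-5-pentylphenyl 4-(benzyloxy)-2-methoxy-6-propylbenzoate | CCCCCc1cc(OC(=O)c2c(CCC)cc(OCc3ccccc3)cc2OC)cc(O)c1C(C)=O
A4 | alternative 2 | 4-acetyl-2,3-dihydroxy-5-pentylphenyl 4-(benzyloxy)-2-methoxy-6-propylbenzoate | CCCCCc1cc(OC(=O)c2c(CCC)cc(OCc3ccccc3)cc2OC)c(O)c(O)c1C(C)=O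
A5 | alternative 3 | 3-acetyl-2,6-bis(benzyloxy)-4-pentylphenyl hex-2-ynoate | CCCCCc1cc(OCc2ccccc2)c(OC(=O)C#CCCC)c(OCc2ccccc2)c1C(C)=O
A6 | alternative 3 | 1,1-dimethoxy-3-(trimethylsilyloxy)buta-1,3-diene | COC(OC)=CC(=C)O[Si](C)(C)C
A7 | alternative 3 | 3-acetyl-2,6-bis(benzyloxy)-4-pentylphenyl 4-hydroxy-2-methoxy-6-propylbenzoate | CCCCCc1cc(OCc2ccccc2)c(OC(=O)c2c(CCC)cc(O)cc2OC)c(OCc2ccccc2)c1C(C)=O
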